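Readings and results were generated by integration with made-up constants, and the scatter is random.

The constants of this flask's steps are not told, so the readings must stand in for them. The dawn run is the flask itself, followed up to its last reading, and the summer run is the same charge a little cooler.

| setting | dawn | summer | flask |
|---|---|---|---|
| substrate | 0.25 M | 0.25 M | 0.25 M |
| reagent | 0.275 M | 0.275 M | 0.275 M |
| free catalyst | 2.5 mM | 2.5 mM | 2.5 mM |
| temperature | 100 °C | 95 °C | 100 °C |
| remark | the very flask that is asked about, followed so far | run made earlier |  |
| time |  |  | 80 min |

| run | time / min | target / % | substrate / % |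
|---|---|---|---|
| dawn | 8.00 | 39.4 | 60.2 |
| dawn | 15.0 | 46.0 | 54.2 |
| dawn | 25.0 | 49.2 | 53.3 |
| dawn | 30.0 | 46.9 | 51.5 |
| dawn | 40.0 | 48.1 | 50.9 |
| dawn | 50.0 | 49.9 | 49.1 |
| summer | 8.00 | 37.0 | 62.4 |
| summer | 15.0 | 47.1 | 52.4 |
| summer | 25.0 | 52.1 | 47.4 |
| summer | 30.0 | 51.3 | 47.9 |
| summer | 40.0 | 54.8 | 45.3 |
| summer | 50.0 | 55.3 | 45.2 |

(readings scatter by 1 percentage point)

- cedar: at 80 min take out 90% of the target then present, then wait 2.5 h
- maple: at 80 min raise the temperature by 15 K, then wait 2.5 h
- birch: at 80 min add free catalyst, 100% of the amount charged, then wait 2.5 h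
- elm: at 80 min add reagent, 100% of the amount charged, then wait 2.5 h
- ash: change nothing and wait 2.5 h more

- target that was removed still counts
- additions bring no volume worth counting

* target, in percent of the substrate first charged, at 80 min
* which option adds most target ("none" when 2 percentage points or less is all one gets) (cedar / maple / birch / elm / ash / none)
* target present, with what was taken out counted in, in percent of the substrate first charged, after cedar
* target present, with what was taken out counted in, in percent of the substrate first charged, after elm

The ledger is kept in substrate, the limiting reagent, with 1.10 equivalents of reagent against it. Each mole charged stands in one of 3 entries: still substrate, turned into target, or held on the catalyst. If one catalyst holds one substrate, that last entry takes at most 1.00% of the charge. The dawn readings at 50.0 min add up to 99.0%, so the books close within the scatter.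

The dawn target readings show no steady rise from 25.0 min on, so the fraction left is the entry to read. The mean of the dawn substrate readings from that time on is 51.2%, which puts target at 48.8% at 80 min if the flat stretch holds. If each target took one reagent, c(reagent) stands at 0.153 M.

This gives the quantity to carry: the stall quotient, c(target) divided by c(substrate) and by c(reagent) in the stopped flask, 6.23 M⁻¹. A flask at equilibrium keeps one quotient at one temperature whatever the charge, but a flask with a dead catalyst need not. The summer run gives 8.17 M⁻¹, higher than dawn. But the two runs share one charge, so this comparison does not tell an equilibrium from a dead catalyst.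

The forecast gives 49.8% (48.5% to 51.5%), which is 1 percentage point above the target reckoned here. It names birch, and puts cedar at 49.8% (48.5% to 68%) and elm at 50.5% (48.5% to 71%). Its stance is “I lean slightly towards dead catalyst.”

The flask gives 48.9%. Birch is best and adds 7.4 points, while cedar and elm leave target at 48.9% and 48.9%.

    reagent + free catalyst ⇌ catalyst intermediate A (K = 9.03 M⁻¹, k = 1.90 M⁻¹ s⁻¹, Ea = 75.0 kJ mol⁻¹, ΔH = −49.0 kJ mol⁻¹)
    substrate + catalyst intermediate A ⇌ catalyst intermediate B (K = 9.32 M⁻¹, k = 5.80 M⁻¹ s⁻¹, Ea = 71.0 kJ mol⁻¹, ΔH = −7.00 kJ mol⁻¹)
    catalyst intermediate B ⇌ free catalyst + target (K = 0.140 M, k = 1.10 s⁻¹, Ea = 76.0 kJ mol⁻¹, ΔH = −43.0 kJ mol⁻¹)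
    catalyst intermediate A → spent catalyst (k = 0.00642 s⁻¹, Ea = 99.0 kJ mol⁻¹)
    (constants at 100 °C)

The equations put the equilibrium quotient at 100 °C at 11.8 M⁻¹, and the amounts standing in the flask at 80 min give a lower stall quotient, 6.37 M⁻¹, so this flask stopped short of equilibrium, with >99.9% of its catalyst spent. Part of the reason shows in the run without the reaction of catalyst intermediate A to spent catalyst: target reaches 59.3% at 80 min, and birch's gain becomes −0.36 points. In the neighbour flask with 0.69 M of reagent, its catalyst >99.9% spent, target stands at 63.6% at 80 min, and the stall quotient is lower than the 6.23 M⁻¹ read from the dawn run, at 3.31 M⁻¹.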